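## Retrosynthetic overview

1. The last bond is N–C(quinone): addition–elimination of aminoresorcinol ester 35 on methoxyquinone 29. Both halves carry the same decalin, so one building block (neopentyl iodide 22, turned into one batch of neopentylzinc chloride 26) is made once and used twice.
2. Both C11–aryl bonds come from Negishi coupling of organozinc 26 with aryl bromides 24 (quinone half) and 32 (benzoate half).
3. Ring A of the decalin is a cyclohexene (C1–C2–C3=C4–C5–C10) whose C3=C4 double bond lies next to the quaternary ring-fusion carbon C5, and the C5–C10 bond is shared by ring A and ring B. This is the retron of an intramolecular Diels–Alder reaction: cutting C5–C10 and C1–C2 gives the acyclic (2E,8E)-trienal 18 (diene C2=C3–C4=C5, dienophile C1=C10, tether C6–C9), with a formyl group on C1 as a removable activator.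
4. Trienal 18: the C8/C9 stereodiad comes from a chiral-pool δ-lactone by enolate alkylation; the tetrasubstituted (E)-diene comes from Negishi coupling with an (E)-enol tosylate, then methylenation.
5. Ring order: the arene rings are bought; rings A and B of the decalin form together in step 14 and are the only rings made.

Key step: step 14

Remark on the chemistry: decalin carbons are numbered C1–C10 (C5–C10 ring fusion, C3=C4 double bond, C8 = CH(CH3), C9 quaternary), the CH2 between C9 and the arene or quinone is C11, and acyclic precursors keep these numbers; "Dec" = (1R,2S,4aS,8aS)-1,2,4a,5-tetramethyl-1,2,3,4,4a,7,8,8a-octahydronaphthalen-1-yl, with the descriptors as they read when the attached CH2 carries an arene or quinone carbon (the spatial arrangement is that of 20–22, where the 8a descriptor reads R only because the substituent priorities differ); compounds 1, 9, 23 and 30 are assumed to be purchased.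

## Route

Step 1
Reactants: 1 methyl hydrogen (R)-3-methylglutarate
Product: 3 (S)-4-methyloxan-2-one, via hydroxy acid 2 (not isolated)
Conditions: NaH (1.0 equiv), THF, 0 °C; LiBH4, THF, rt → 50 °C; then 3 M HCl, rt → 40 °C
Reagents that add atoms: none
Why: Chemoselective borohydride reduction of the ester beside the carboxylate salt, then acid-induced lactonisation, should give the lactone whose carbonyl is the former acid carbon, so the purchased stereocentre (later C8) is carried over without any bond to it being touched.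

Step 2
Reactants: 3 (S)-4-methyloxan-2-one
Product: 4 (3R,4S)-3,4-dimethyloxan-2-one
Conditions: LiN(i-Pr)2, THF, −78 °C; MeI, −78 → −40 °C
Reagents that add atoms: iodomethane CI
Why: Lactone enolate alkylation should place the new methyl trans to the C4 methyl, although this centre is planarised again in step 3.

Step 3
Reactants: 4 (3R,4S)-3,4-dimethyloxan-2-one
Product: 5 (3S,4S)-3-[(benzyloxy)methyl]-3,4-dimethyloxan-2-one
Conditions: LiN(i-Pr)2, THF/DMPU, −78 °C; BnOCH2Cl, −78 → −30 °C
Reagents that add atoms: benzyl chloromethyl ether ClCOCc1ccccc1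
Why: Enolate alkylation to a quaternary carbon, in which allylic 1,2-strain in the tetrasubstituted enolate turns the neighbouring methyl pseudoaxial and the electrophile should enter anti to it, setting the later C9 with CH2OBn (later C11) trans and CH3 cis to the C8 methyl.

Step 4
Reactants: 5 (3S,4S)-3-[(benzyloxy)methyl]-3,4-dimethyloxan-2-one
Product: 6 (2R,3S)-2-[(benzyloxy)methyl]-2,3-dimethylpentane-1,5-diol
Conditions: LiAlH4, THF, 0 °C → rt
Reagents that add atoms: none
Why: Hydride reduction of the lactone to the 1,5-diol touches no stereocentre.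

Step 5
Reactants: 6 (2R,3S)-2-[(benzyloxy)methyl]-2,3-dimethylpentane-1,5-diol
Product: 7 (2R,3S)-2-[(benzyloxy)methyl]-5-iodo-2,3-dimethylpentan-1-ol
Conditions: I2, PPh3, imidazole, CH2Cl2, −20 → 0 °C
Reagents that add atoms: iodine II
Why: In this Appel-type iodination the unhindered primary hydroxyl (later C6) should react far faster than the neopentyl hydroxyl on the quaternary carbon.

Step 6
Reactants: 7 (2R,3S)-2-[(benzyloxy)methyl]-5-iodo-2,3-dimethylpentan-1-ol
Product: 8 (2S,3S)-2-[(benzyloxy)methyl]-5-iodo-2,3-dimethylpentyl acetate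
Conditions: Ac2O, pyridine, DMAP (cat.), CH2Cl2, 0 °C
Reagents that add atoms: acetic anhydride CC(=O)OC(C)=O
Why: DMAP-catalysed acetylation masks the neopentyl alcohol (later C10) as an ester that tolerates the organozinc step and is removed by the hydride in step 9.

Step 7
Reactants: 9 ethyl 2-methyl-3-oxobutanoate
Product: 10 ethyl (2E)-2-methyl-3-(tosyloxy)but-2-enoate
Conditions: TsCl, N-methylimidazole, Et3N, MeCN, 0 °C
Reagents that add atoms: 4-toluenesulfonyl chloride Cc1ccc(cc1)S(Cl)(=O)=O
Why: Amine-mediated, non-chelating enol sulfonylation of an α-substituted β-keto ester should give the (E)-enol tosylate with the tosyloxy group trans to the ester.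

Step 8
Reactants: 8 (2S,3S)-2-[(benzyloxy)methyl]-5-iodo-2,3-dimethylpentyl acetate; 10 ethyl (2E)-2-methyl-3-(tosyloxy)but-2-enoate
Product: 12 ethyl (2E,6S,7S)-8-acetoxy-7-[(benzyloxy)methyl]-2,3,6,7-tetramethyloct-2-enoate, via alkylzinc iodide 11 (not isolated)
Conditions: Zn dust, LiCl, THF, 40 °C; then 10, PdCl2(dppf) (5 mol%), THF, 50 °C
Reagents that add atoms: none
Why: Zinc insertion into the primary C–I bond followed by Negishi coupling with the enol tosylate proceeds with retention of olefin geometry, so the chain (C6) should end up trans to the ester carbon (later C3) on the tetrasubstituted C4=C5 double bond.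

Step 9
Reactants: 12 ethyl (2E,6S,7S)-8-acetoxy-7-[(benzyloxy)methyl]-2,3,6,7-tetramethyloct-2-enoate
Product: 13 (2E,6S,7R)-7-[(benzyloxy)methyl]-2,3,6,7-tetramethyloct-2-ene-1,8-diol
Conditions: i-Bu2AlH (excess), CH2Cl2, −78 → 0 °C; aq. potassium sodium tartrate work-up
Reagents that add atoms: none
Why: Aluminium hydride reduction should convert the conjugated ester into the allylic alcohol and cleave the acetate in the same operation.

Step 10
Reactants: 13 (2E,6S,7R)-7-[(benzyloxy)methyl]-2,3,6,7-tetramethyloct-2-ene-1,8-diol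
Product: 14 (2E,6S,7R)-7-[(benzyloxy)methyl]-8-hydroxy-2,3,6,7-tetramethyloct-2-enal
Conditions: MnO2 (activated), CH2Cl2, rt
Reagents that add atoms: none
Why: MnO2 oxidises only the allylic alcohol under neutral conditions, leaving the neopentyl alcohol and the olefin geometry untouched.

Step 11
Reactants: 14 (2E,6S,7R)-7-[(benzyloxy)methyl]-8-hydroxy-2,3,6,7-tetramethyloct-2-enal
Product: 15 (2R,3S,6E)-2-[(benzyloxy)methyl]-2,3,6,7-tetramethylnona-6,8-dien-1-ol
Conditions: Ph3PCH3Br, KN(SiMe3)2 (excess), THF, −78 → 0 °C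
Reagents that add atoms: methyltriphenylphosphonium bromide C[P+](c1ccccc1)(c1ccccc1)c1ccccc1.[Br-]
Why: Wittig methylenation at low temperature (to avoid γ-deprotonation and E/Z scrambling) should give the (E)-3,4-dimethyl-1,3-diene, with the free hydroxyl carried as its alkoxide.

Step 12
Reactants: 15 (2R,3S,6E)-2-[(benzyloxy)methyl]-2,3,6,7-tetramethylnona-6,8-dien-1-ol
Product: 16 (2S,3S,6E)-2-[(benzyloxy)methyl]-2,3,6,7-tetramethylnona-6,8-dienal
Conditions: Dess–Martin periodinane, pyridine, CH2Cl2, 0 °C → rt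
Reagents that add atoms: none
Why: Dess–Martin oxidation of the neopentyl alcohol gives an aldehyde whose α-carbon is quaternary, so it cannot epimerise.

Step 13
Reactants: 16 (2S,3S,6E)-2-[(benzyloxy)methyl]-2,3,6,7-tetramethylnona-6,8-dienal
Product: 18 (2E,4R,5S,8E)-4-[(benzyloxy)methyl]-4,5,8,9-tetramethylundeca-2,8,10-trienal, via unsaturated imine 17 (not isolated)
Conditions: (EtO)2P(O)CH2CH=N-c-C6H11, NaH, THF, 0 °C → rt; then aq. oxalic acid, rt
Reagents that add atoms: diethyl [2-(cyclohexylimino)ethyl]phosphonate CCOP(=O)(OCC)CC=NC1CCCCC1; water O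
Why: Horner–Wadsworth–Emmons formyl-olefination, which works on hindered non-enolisable aldehydes, followed by mild hydrolysis of the unsaturated imine should give the (E)-enal.

Step 14
Reactants: 18 (2E,4R,5S,8E)-4-[(benzyloxy)methyl]-4,5,8,9-tetramethylundeca-2,8,10-trienal
Product: 19 (1S,4aS,7S,8R,8aR)-8-[(benzyloxy)methyl]-4,4a,7,8-tetramethyl-1,2,4a,5,6,7,8,8a-octahydronaphthalene-1-carbaldehyde
Conditions: Me2AlCl (1.5 equiv), CH2Cl2, −78 → 0 °C
Reagents that add atoms: none
Why: Lewis acid-promoted type 1 intramolecular Diels–Alder reaction of a 1,7,9-decatriene: Me2AlCl binds the enal carbonyl, lowers the dienophile LUMO and lets the C2=C3–C4=C5 diene add across C1=C10 in a concerted, asynchronous [4+2] process, the closest known type being the Lewis acid-catalysed cyclisation of (2E,8E)-deca-2,8,10-trienals and -trienoates to trans-fused octalins. Ring A is closed by the cycloaddition itself through the new C5–C10 and C1–C2 bonds, and ring B closes in the same event because the four-carbon tether C6–C9 links the diene terminus C5 to the dienophile carbon C10 (fused mode, six-membered carbocycle). C5 and C10 are controlled by olefin geometry and the endo rule: the (8E)-diene carries the tether outside and the C5 methyl inside, and the endo orientation of the aluminium-bound formyl group of the (2E)-enal forces the tether anti, so the C5 methyl and H10 end up trans (trans-decalin); the formyl-bearing C1 is a transient centre removed in step 15. The absolute sense is relayed from C8/C9 through a chair-like tether with the C8 methyl and the C9 CH2OBn group equatorial and the C9 methyl axial, whereas the other trans-fused transition state needs an axial C8 methyl and an axial CH2OBn group syn to the inside methyl. The step needs endo/exo and π-facial selectivity plus enough reactivity at the fully substituted diene terminus; these are secured by Lewis acid activation at low temperature, which also suppresses the thermal 1,5-hydrogen shift of the Z-methyl diene.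

Step 15
Reactants: 19 (1S,4aS,7S,8R,8aR)-8-[(benzyloxy)methyl]-4,4a,7,8-tetramethyl-1,2,4a,5,6,7,8,8a-octahydronaphthalene-1-carbaldehyde
Product: 20 (1R,2S,4aS,8aR)-1-[(benzyloxy)methyl]-1,2,4a,5-tetramethyl-1,2,3,4,4a,7,8,8a-octahydronaphthalene
Conditions: RhCl(PPh3)3 (1.1 equiv), toluene, 110 °C
Reagents that add atoms: none
Why: Tsuji–Wilkinson decarbonylation (formyl C–H oxidative addition, CO extrusion, C–H reductive elimination) should remove the activating group and leave C1 as CH2 without touching the trisubstituted alkene or the benzyl ether.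

Step 16
Reactants: 20 (1R,2S,4aS,8aR)-1-[(benzyloxy)methyl]-1,2,4a,5-tetramethyl-1,2,3,4,4a,7,8,8a-octahydronaphthalene
Product: 21 [(1R,2S,4aS,8aR)-1,2,4a,5-tetramethyl-1,2,3,4,4a,7,8,8a-octahydronaphthalen-1-yl]methanol
Conditions: lithium 4,4′-di-tert-butylbiphenylide, THF, −78 °C; then NH4Cl
Reagents that add atoms: none
Why: Reductive cleavage of the benzyl ether by an arene radical anion (dissolving-metal type) does not reduce the isolated trisubstituted double bond.

Step 17
Reactants: 21 [(1R,2S,4aS,8aR)-1,2,4a,5-tetramethyl-1,2,3,4,4a,7,8,8a-octahydronaphthalen-1-yl]methanol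
Product: 22 (1R,2S,4aS,8aR)-1-(iodomethyl)-1,2,4a,5-tetramethyl-1,2,3,4,4a,7,8,8a-octahydronaphthalene
Conditions: I2, PPh3, imidazole, toluene, 90 °C
Reagents that add atoms: iodine II
Why: Appel iodination, in which iodide displaces the alkoxyphosphonium group by SN2 at the neopentyl carbon on heating, should proceed without skeletal rearrangement.

Step 18
Reactants: 23 1,2,4,5-tetramethoxybenzene
Product: 24 3-bromo-1,2,4,5-tetramethoxybenzene
Conditions: N-bromosuccinimide, MeCN, 0 °C → rt
Reagents that add atoms: N-bromosuccinimide O=C1CCC(=O)N1Br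
Why: Electrophilic aromatic bromination, where the two free positions are equivalent and the first bromine slows a second substitution.

Step 19
Reactants: 22 (1R,2S,4aS,8aR)-1-(iodomethyl)-1,2,4a,5-tetramethyl-1,2,3,4,4a,7,8,8a-octahydronaphthalene
Product: 26 {[(1R,2S,4aS,8aR)-1,2,4a,5-tetramethyl-1,2,3,4,4a,7,8,8a-octahydronaphthalen-1-yl]methyl}zinc chloride, via alkyllithium 25 (not isolated)
Conditions: t-BuLi (2.0 equiv), Et2O, −78 °C; ZnCl2 (1.1 equiv, 1.0 M in THF), −78 °C → rt; iodometric titration; kept as a stock solution under argon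
Reagents that add atoms: zinc chloride Cl[Zn]Cl
Why: Iodine–lithium exchange at the primary neopentyl iodide is fast and irreversible with two equivalents of t-BuLi (the second consumes the tert-butyl iodide formed), and transmetalation with ZnCl2 should give a neopentylzinc chloride without β-hydrogen that is free of alkyllithium and stable in solution, so one batch is divided between the couplings of steps 20 and 25.

Step 20
Reactants: 24 3-bromo-1,2,4,5-tetramethoxybenzene; 26 {[(1R,2S,4aS,8aR)-1,2,4a,5-tetramethyl-1,2,3,4,4a,7,8,8a-octahydronaphthalen-1-yl]methyl}zinc chloride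
Product: 27 3-(DecCH2)-1,2,4,5-tetramethoxybenzene
Conditions: Pd(OAc)2 (5 mol%), SPhos (10 mol%), THF/NMP, 60 °C
Reagents that add atoms: none
Why: Negishi coupling, where the neopentylzinc reagent has no β-hydrogen so β-hydride elimination cannot compete, and a biarylphosphine ligand serves the doubly ortho-substituted aryl bromide.

Step 21
Reactants: 27 3-(DecCH2)-1,2,4,5-tetramethoxybenzene
Product: 28 3-(DecCH2)-2,5-dimethoxycyclohexa-2,5-diene-1,4-dione
Conditions: (NH4)2Ce(NO3)6, MeCN/H2O, 0 °C
Reagents that add atoms: water O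
Why: Oxidative demethylation of a 1,4-dimethoxyarene to the p-quinone, in which both para pairs of methoxy groups lead to the same quinone and the trisubstituted alkene is tolerated.

Step 22
Reactants: 28 3-(DecCH2)-2,5-dimethoxycyclohexa-2,5-diene-1,4-dione
Product: 29 3-(DecCH2)-2-hydroxy-5-methoxycyclohexa-2,5-diene-1,4-dione
Conditions: KOH, MeOH/H2O, rt; then 1 M HCl
Reagents that add atoms: potassium hydroxide [K+].[OH-]
Why: Addition–elimination of hydroxide at a vinylogous ester, where the methoxy group next to the bulky side chain is twisted out of conjugation and should be the one hydrolysed, as is known for 3-alkyl-2,5-dimethoxybenzoquinones.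

Step 23
Reactants: 30 methyl 5-bromo-2,4-dihydroxybenzoate
Product: 31 methyl 5-bromo-2,4-dihydroxy-3-nitrobenzoate
Conditions: HNO3 (65%, 1.05 equiv), AcOH, 10 °C → rt
Reagents that add atoms: nitric acid O[N+](=O)[O-]
Why: Electrophilic nitration of the resorcinol ring, where the carbon between the two hydroxyls is the only activated free position because C5 is blocked by bromine.

Step 24
Reactants: 31 methyl 5-bromo-2,4-dihydroxy-3-nitrobenzoate
Product: 32 methyl 2,4-diacetoxy-5-bromo-3-nitrobenzoate
Conditions: Ac2O, pyridine, DMAP (cat.), CH2Cl2, rt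
Reagents that add atoms: acetic anhydride CC(=O)OC(C)=O
Why: Acetylation removes both acidic phenol protons before the organozinc step.

Step 25
Reactants: 26 {[(1R,2S,4aS,8aR)-1,2,4a,5-tetramethyl-1,2,3,4,4a,7,8,8a-octahydronaphthalen-1-yl]methyl}zinc chloride; 32 methyl 2,4-diacetoxy-5-bromo-3-nitrobenzoate
Product: 33 methyl 2,4-diacetoxy-5-(DecCH2)-3-nitrobenzoate
Conditions: Pd(OAc)2 (5 mol%), SPhos (10 mol%), THF, 50 °C
Reagents that add atoms: none
Why: Negishi coupling as in step 20, relying on the tolerance of organozinc reagents for nitro, ester and aryl acetate groups and on a reagent solution that contains no residual alkyllithium.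

Step 26
Reactants: 33 methyl 2,4-diacetoxy-5-(DecCH2)-3-nitrobenzoate
Product: 34 methyl 5-(DecCH2)-2,4-dihydroxy-3-nitrobenzoate
Conditions: K2CO3, MeOH, 0 °C → rt; then 1 M HCl
Reagents that add atoms: none
Why: Methanolysis (transesterification) of the activated aryl acetates leaves the methyl ester unchanged in methanol.

Step 27
Reactants: 34 methyl 5-(DecCH2)-2,4-dihydroxy-3-nitrobenzoate
Product: 35 methyl 3-amino-5-(DecCH2)-2,4-dihydroxybenzoate
Conditions: Zn dust, AcOH, THF, 0 °C → rt, argon
Reagents that add atoms: none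
Why: Dissolving-metal reduction of the nitro group to the aniline uses no hydrogenation catalyst, so the alkene is safe.

Step 28
Reactants: 29 3-(DecCH2)-2-hydroxy-5-methoxycyclohexa-2,5-diene-1,4-dione; 35 methyl 3-amino-5-(DecCH2)-2,4-dihydroxybenzoate
Product: 36 nakijiquinone F
Conditions: NaHCO3, EtOH/H2O (degassed), 45 °C, argon; then 1 M HCl to pH 3
Reagents that add atoms: none
Why: Addition–elimination turning a vinylogous ester into a vinylogous amide: the aniline nitrogen attacks the methoxy-bearing quinone carbon next to the CH and methoxide leaves, while the deprotonated hydroxyl-bearing carbon is unreactive, which fixes the regiochemistry.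

## Compound list

1 | methyl hydrogen (R)-3-methylglutarate | COC(=O)C[C@H](C)CC(=O)O | starting material
2 | (3S)-5-hydroxy-3-methylpentanoic acid | O=C(O)C[C@@H](C)CCO | intermediate
3 | (S)-4-methyloxan-2-one | O=C1C[C@@H](C)CCO1 | intermediate
4 | (3R,4S)-3,4-dimethyloxan-2-one | O=C1[C@H](C)[C@@H](C)CCO1 | intermediate
5 | (3S,4S)-3-[(benzyloxy)methyl]-3,4-dimethyloxan-2-one | O=C1[C@](C)(COCc2ccccc2)[C@@H](C)CCO1 | intermediate
6 | (2R,3S)-2-[(benzyloxy)methyl]-2,3-dimethylpentane-1,5-diol | OC[C@](C)(COCc1ccccc1)[C@@H](C)CCO | intermediate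
7 | (2R,3S)-2-[(benzyloxy)methyl]-5-iodo-2,3-dimethylpentan-1-ol | OC[C@](C)(COCc1ccccc1)[C@@H](C)CCI | intermediate
8 | (2S,3S)-2-[(benzyloxy)methyl]-5-iodo-2,3-dimethylpentyl acetate | CC(=O)OC[C@](C)(COCc1ccccc1)[C@@H](C)CCI | intermediate
9 | ethyl 2-methyl-3-oxobutanoate | CCOC(=O)C(C)C(C)=O | starting material
10 | ethyl (2E)-2-methyl-3-(tosyloxy)but-2-enoate | CCOC(=O)/C(C)=C(\C)OS(=O)(=O)c1ccc(C)cc1 | intermediate
11 | [(3S,4S)-5-acetoxy-4-[(benzyloxy)methyl]-3,4-dimethylpentyl]zinc iodide | CC(=O)OC[C@](C)(COCc1ccccc1)[C@@H](C)CC[Zn]I | intermediate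
12 | ethyl (2E,6S,7S)-8-acetoxy-7-[(benzyloxy)methyl]-2,3,6,7-tetramethyloct-2-enoate | CCOC(=O)/C(C)=C(\C)CC[C@H](C)[C@@](C)(COCc1ccccc1)COC(C)=O | intermediate
13 | (2E,6S,7R)-7-[(benzyloxy)methyl]-2,3,6,7-tetramethyloct-2-ene-1,8-diol | OC/C(C)=C(\C)CC[C@H](C)[C@@](C)(COCc1ccccc1)CO | intermediate
14 | (2E,6S,7R)-7-[(benzyloxy)methyl]-8-hydroxy-2,3,6,7-tetramethyloct-2-enal | O=C/C(C)=C(\C)CC[C@H](C)[C@@](C)(COCc1ccccc1)CO | intermediate
15 | (2R,3S,6E)-2-[(benzyloxy)methyl]-2,3,6,7-tetramethylnona-6,8-dien-1-ol | C=C/C(C)=C(\C)CC[C@H](C)[C@@](C)(COCc1ccccc1)CO | intermediate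
16 | (2S,3S,6E)-2-[(benzyloxy)methyl]-2,3,6,7-tetramethylnona-6,8-dienal | C=C/C(C)=C(\C)CC[C@H](C)[C@@](C)(COCc1ccccc1)C=O | intermediate
17 | N-cyclohexyl imine of trienal 18 | C=C/C(C)=C(\C)CC[C@H](C)[C@@](C)(COCc1ccccc1)/C=C/C=NC1CCCCC1 | intermediate
18 | (2E,4R,5S,8E)-4-[(benzyloxy)methyl]-4,5,8,9-tetramethylundeca-2,8,10-trienal | C=C/C(C)=C(\C)CC[C@H](C)[C@@](C)(COCc1ccccc1)/C=C/C=O | intermediate
19 | (1S,4aS,7S,8R,8aR)-8-[(benzyloxy)methyl]-4,4a,7,8-tetramethyl-1,2,4a,5,6,7,8,8a-octahydronaphthalene-1-carbaldehyde | c1ccccc1COC[C@]2(C)[C@@H](C)CC[C@]3(C)C(C)=CC[C@H](C=O)[C@@H]23 | intermediate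
20 | (1R,2S,4aS,8aR)-1-[(benzyloxy)methyl]-1,2,4a,5-tetramethyl-1,2,3,4,4a,7,8,8a-octahydronaphthalene | c1ccccc1COC[C@]2(C)[C@@H](C)CC[C@]3(C)C(C)=CCC[C@@H]23 | intermediate
21 | [(1R,2S,4aS,8aR)-1,2,4a,5-tetramethyl-1,2,3,4,4a,7,8,8a-octahydronaphthalen-1-yl]methanol | OC[C@]1(C)[C@@H](C)CC[C@]2(C)C(C)=CCC[C@@H]12 | intermediate
22 | (1R,2S,4aS,8aR)-1-(iodomethyl)-1,2,4a,5-tetramethyl-1,2,3,4,4a,7,8,8a-octahydronaphthalene | IC[C@]1(C)[C@@H](C)CC[C@]2(C)C(C)=CCC[C@@H]12 | intermediate
23 | 1,2,4,5-tetramethoxybenzene | COc1cc(OC)c(OC)cc1OC | starting material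
24 | 3-bromo-1,2,4,5-tetramethoxybenzene | COc1cc(OC)c(OC)c(Br)c1OC | intermediate
25 | {[(1R,2S,4aS,8aS)-1,2,4a,5-tetramethyl-1,2,3,4,4a,7,8,8a-octahydronaphthalen-1-yl]methyl}lithium (DecCH2Li) | [Li]C[C@]1(C)[C@@H](C)CC[C@]2(C)C(C)=CCC[C@@H]12 | intermediate
26 | {[(1R,2S,4aS,8aR)-1,2,4a,5-tetramethyl-1,2,3,4,4a,7,8,8a-octahydronaphthalen-1-yl]methyl}zinc chloride (DecCH2ZnCl) | Cl[Zn]C[C@]1(C)[C@@H](C)CC[C@]2(C)C(C)=CCC[C@@H]12 | intermediate
27 | 3-(DecCH2)-1,2,4,5-tetramethoxybenzene | COc1cc(OC)c(OC)c(C[C@]2(C)[C@@H](C)CC[C@]3(C)C(C)=CCC[C@@H]23)c1OC | intermediate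
28 | 3-(DecCH2)-2,5-dimethoxycyclohexa-2,5-diene-1,4-dione | COC1=CC(=O)C(OC)=C(C[C@]2(C)[C@@H](C)CC[C@]3(C)C(C)=CCC[C@@H]23)C1=O | intermediate
29 | 3-(DecCH2)-2-hydroxy-5-methoxycyclohexa-2,5-diene-1,4-dione | COC1=CC(=O)C(O)=C(C[C@]2(C)[C@@H](C)CC[C@]3(C)C(C)=CCC[C@@H]23)C1=O | intermediate
30 | methyl 5-bromo-2,4-dihydroxybenzoate | COC(=O)c1cc(Br)c(O)cc1O | starting material
31 | methyl 5-bromo-2,4-dihydroxy-3-nitrobenzoate | COC(=O)c1cc(Br)c(O)c([N+](=O)[O-])c1O | intermediate
32 | methyl 2,4-diacetoxy-5-bromo-3-nitrobenzoate | COC(=O)c1cc(Br)c(OC(C)=O)c([N+](=O)[O-])c1OC(C)=O | intermediate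
33 | methyl 2,4-diacetoxy-5-(DecCH2)-3-nitrobenzoate | COC(=O)c1cc(C[C@]2(C)[C@@H](C)CC[C@]3(C)C(C)=CCC[C@@H]23)c(OC(C)=O)c([N+](=O)[O-])c1OC(C)=O | intermediate
34 | methyl 5-(DecCH2)-2,4-dihydroxy-3-nitrobenzoate | COC(=O)c1cc(C[C@]2(C)[C@@H](C)CC[C@]3(C)C(C)=CCC[C@@H]23)c(O)c([N+](=O)[O-])c1O | intermediate
35 | methyl 3-amino-5-(DecCH2)-2,4-dihydroxybenzoate | COC(=O)c1cc(C[C@]2(C)[C@@H](C)CC[C@]3(C)C(C)=CCC[C@@H]23)c(O)c(N)c1O | intermediate
36 | nakijiquinone F | COC(=O)c1cc(C[C@]2(C)[C@@H](C)CC[C@]3(C)C(C)=CCC[C@@H]23)c(O)c(NC2=CC(=O)C(O)=C(C[C@]3(C)[C@@H](C)CC[C@]4(C)C(C)=CCC[C@@H]34)C2=O)c1O | target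

## Step count and risks

Total step count: 28. Longest linear sequence: 21 steps (steps 1–6, 8–17, 19, 25–28).

Steps most likely to fail:

Step 14. The cycloaddition may be slow at the fully substituted diene terminus; endo/exo or π-facial discrimination may be poor; or the Lewis acid may trigger ene reaction or oligomerisation of the electron-rich diene. Fallback: set out from aldehyde 16 and switch to a thermal, nitro-activated cycloaddition. Henry addition of nitromethane (tetramethylguanidine cat.) should give the nitro alcohol F1, and dehydration (MsCl, Et3N) the (E)-nitroalkene F2. Heating F2 in toluene at 80–110 °C without Lewis acid should give, with endo-nitro preference, the trans-fused nitro-octalin F3. Radical denitration (Bu3SnH, AIBN, toluene, 110 °C) comes back to the route at benzyl ether 20, bypassing step 15 as well.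

Step 28. Electron transfer between the electron-rich aminoresorcinol and the quinone, air oxidation of 35, or condensation of an ortho-hydroxyl with the quinone carbonyl may compete with substitution. Fallback: set out from nitrophenol 31 and keep the phenols masked until the end. MOMCl and i-Pr2NEt should give the bis(methoxymethyl) ether F6; Negishi coupling with organozinc 26 the nitroarene F7; Zn/AcOH the protected aniline F8. Substitution on quinone 29 (NaHCO3, EtOH, 60 °C) should give the protected coupling product F9, and mild acid (HCl in MeOH, rt) comes back at 36.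

Step 20. Transmetalation and reductive elimination may stall at the doubly ortho-substituted, electron-rich arylpalladium intermediate, with protodemetalation of the organozinc reagent taking over. Fallback: set out from alcohol 21 and use polar addition instead of cross-coupling for this half. Dess–Martin oxidation should give the neopentyl aldehyde F4; addition of 2,3,5,6-tetramethoxyphenyllithium (from 23, n-BuLi, TMEDA, THF) the benzylic alcohol F5; benzylic hydrogenolysis with Li in liquid NH3 comes back at 27.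

## Further compounds

F1 | step 14 | (3S,4S,7E)-3-[(benzyloxy)methyl]-3,4,7,8-tetramethyl-1-nitrodeca-7,9-dien-2-ol (carbinol epimers) | C=C/C(C)=C(\C)CC[C@H](C)[C@@](C)(COCc1ccccc1)C(O)C[N+](=O)[O-]
F2 | step 14 | (1E,3R,4S,7E)-3-[(benzyloxy)methyl]-3,4,7,8-tetramethyl-1-nitrodeca-1,7,9-triene | C=C/C(C)=C(\C)CC[C@H](C)[C@@](C)(COCc1ccccc1)/C=C/[N+](=O)[O-]
F3 | step 14 | trans-fused 1-nitro analogue of 20 (nitro on C1, cis to H10) | c1ccccc1COC[C@]2(C)[C@@H](C)CC[C@]3(C)C(C)=CC[C@H]([N+](=O)[O-])[C@@H]23
F4 | step 20 | (1R,2S,4aS,8aR)-1,2,4a,5-tetramethyl-1,2,3,4,4a,7,8,8a-octahydronaphthalene-1-carbaldehyde | O=C[C@]1(C)[C@@H](C)CC[C@]2(C)C(C)=CCC[C@@H]12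
F5 | step 20 | Dec-CH(OH)-(2,3,5,6-tetramethoxyphenyl) (carbinol epimers) | COc1cc(OC)c(OC)c(C(O)[C@]2(C)[C@@H](C)CC[C@]3(C)C(C)=CCC[C@@H]23)c1OC
F6 | step 28 | methyl 5-bromo-2,4-bis(methoxymethoxy)-3-nitrobenzoate | COCOc1c(Br)cc(C(=O)OC)c(OCOC)c1[N+](=O)[O-]
F7 | step 28 | methyl 5-(DecCH2)-2,4-bis(methoxymethoxy)-3-nitrobenzoate | COCOc1c(C[C@]2(C)[C@@H](C)CC[C@]3(C)C(C)=CCC[C@@H]23)cc(C(=O)OC)c(OCOC)c1[N+](=O)[O-]
F8 | step 28 | methyl 3-amino-5-(DecCH2)-2,4-bis(methoxymethoxy)benzoate | COCOc1c(C[C@]2(C)[C@@H](C)CC[C@]3(C)C(C)=CCC[C@@H]23)cc(C(=O)OC)c(OCOC)c1N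
F9 | step 28 | bis(methoxymethyl) ether of nakijiquinone F | COCOc1c(C[C@]2(C)[C@@H](C)CC[C@]3(C)C(C)=CCC[C@@H]23)cc(C(=O)OC)c(OCOC)c1NC1=CC(=O)C(O)=C(C[C@]2(C)[C@@H](C)CC[C@]3(C)C(C)=CCC[C@@H]23)C1=O
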